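**Plan**
1. Retrosynthetic cuts, in order: (a) the allyl–C6 bond together with the aromaticity of ring A, leading back to a C6 ketone that takes up an allyl carbanion and then loses H2O and MeOH. (b) O4–C4a, the closure of ring B, as an intramolecular oxa-Michael addition. (c) C8a–OMe, leading from a p-quinone monoketal back to a 4-alkoxyphenol. (d) C3–H and C3–aryl, by ketone reduction and Weinreb acylation. (e) O1–C2, by Mitsunobu reaction.
2. Enabling feature: in ring A the O1-bearing carbon C8a and the allyl-bearing carbon C6 are para, and the O4-bearing carbon C4a is ortho to C8a and meta to C6. Written as a p-quinone monoketal (C8a = ketal carbon, C6 = C=O), ring A presents C4a as an enone β-carbon, placed so that attack by the C3 oxygen closes a six-membered ring. Its two β-carbons are constitutionally equivalent.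
3. Forward order: the C2–C3 chain is hung on O1 of a monoprotected hydroquinone, ring A is dearomatised, and ring B closes onto it. The carbonyl then takes up the allyl group and ring A is re-aromatised last, so the alkene never meets hydrogenolysis or oxidant.
4. Stereochemistry: C2 (S) comes from methyl (R)-lactate by Mitsunobu inversion. C3 (R) comes from chelation-controlled hydride delivery under 1,2-induction from C2 (erythro chain = cis ring B). Both ring-B oxygens are joined to ring A without any bond change at C2 or C3.

Key step: step 7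

Numbering: locants follow the target, O1–C2(Me)–C3(aryl)–O4–C4a–C5–C6(allyl)–C7–C8–C8a. Ring A is the carbocycle and ring B the dioxane.
Assumption: the descriptors and SMILES for the transient centres C4a and C8a (12, 14) and C6 (14) show the diastereomer expected on steric grounds. All three centres become sp2 in step 8, so any other diastereomer converges on 15.

**Step 1**
Reactants: 1 methyl (R)-lactate; 2 4-(benzyloxy)phenol
Product: 3 methyl (S)-2-[4-(benzyloxy)phenoxy]propanoate
Conditions: PPh3, DIAD, THF, 0 °C → rt
Reagents that add atoms: none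
Why: Mitsunobu etherification of a secondary α-hydroxy ester by a phenol runs by clean SN2 inversion, so the (R)-carbinol of 1 becomes the (S)-aryloxy centre that is C2 of the target.

**Step 2**
Reactants: 3 methyl (S)-2-[4-(benzyloxy)phenoxy]propanoate; 4 3,4,5-trimethoxyphenylmagnesium bromide
Product: 6 (S)-2-[4-(benzyloxy)phenoxy]-1-(3,4,5-trimethoxyphenyl)propan-1-one, via Weinreb amide 5 (not isolated)
Conditions: MeNH(OMe)·HCl, iPrMgCl, THF, −20 °C; then 4, −20 → 0 °C; 1 M HCl quench
Reagents that add atoms: N,O-dimethylhydroxylamine hydrochloride, CNOC.Cl (its atoms are held only in 5)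
Why: Aminolysis of the ester by the chloromagnesium amide gives the Weinreb amide, whose chelated tetrahedral adduct with the aryl Grignard reagent stops at the ketone stage (Weinreb ketone synthesis), and the low temperature should keep the α-aryloxy centre from enolising.

**Step 3**
Reactants: 6 (S)-2-[4-(benzyloxy)phenoxy]-1-(3,4,5-trimethoxyphenyl)propan-1-one
Product: 7 (1R,2S)-2-[4-(benzyloxy)phenoxy]-1-(3,4,5-trimethoxyphenyl)propan-1-ol
Conditions: Zn(BH4)2, Et2O–CH2Cl2, −40 → 0 °C
Reagents that add atoms: none
Why: Cram-chelate-controlled ketone reduction, in which divalent zinc bridges the carbonyl oxygen and the electron-rich aryloxy oxygen, so hydride should enter from the face flanked by the C2 hydrogen rather than the methyl group, setting (1R) and the erythro (anti) relationship that becomes cis in ring B.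

**Step 4**
Reactants: 7 (1R,2S)-2-[4-(benzyloxy)phenoxy]-1-(3,4,5-trimethoxyphenyl)propan-1-ol
Product: 8 tert-butyl{[(1R,2S)-2-[4-(benzyloxy)phenoxy]-1-(3,4,5-trimethoxyphenyl)propyl]oxy}dimethylsilane
Conditions: TBSOTf, 2,6-lutidine, CH2Cl2, 0 °C
Reagents that add atoms: tert-butyldimethylsilyl trifluoromethanesulfonate, CC(C)(C)[Si](C)(C)OS(=O)(=O)C(F)(F)F
Why: Silyl triflate O-silylation of a hindered secondary alcohol masks the C3 oxygen so that it cannot intercept the oxidation of step 6, and no stereocentre is touched.

**Step 5**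
Reactants: 8 the silyl ether of step 4
Product: 9 4-{[(1R,2S)-1-[(tert-butyldimethylsilyl)oxy]-1-(3,4,5-trimethoxyphenyl)propan-2-yl]oxy}phenol
Conditions: H2 (1 atm), Pd/C (10 wt %), EtOAc, rt
Reagents that add atoms: none
Why: Catalytic hydrogenolysis of an aryl benzyl ether is far faster than cleavage of the hindered secondary benzylic silyl ether in a non-protic solvent, and no alkene is present yet.

**Step 6**
Reactants: 9 the phenol of step 5
Product: 10 4-{[(1R,2S)-1-[(tert-butyldimethylsilyl)oxy]-1-(3,4,5-trimethoxyphenyl)propan-2-yl]oxy}-4-methoxycyclohexa-2,5-dien-1-one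
Conditions: PhI(OAc)2, MeOH, 0 °C
Reagents that add atoms: methanol, CO
Why: Oxidative dearomatisation of a 4-alkoxyphenol to a p-quinone monoketal, in which two-electron oxidation of the phenol (the most oxidisable group present) makes C8a electrophilic, methanol adds there, and the silyl ether keeps the C3 oxygen from closing a spiro-dioxolane; C8a is not yet stereogenic.

**Step 7**
Reactants: 10 the silyl-protected quinone monoketal of step 6
Product: 12 (2S,3R,4aR,8aS)-8a-methoxy-2-methyl-3-(3,4,5-trimethoxyphenyl)-2,3,4a,8a-tetrahydro-1,4-benzodioxin-6(5H)-one, via hydroxy dienone 11 (not isolated)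
Conditions: Bu4NF, THF, 0 °C → rt
Reagents that add atoms: none
Why: Fluoride removes the silyl helper and the liberated C3 alkoxide of 11 adds to the enone β-carbon that is the future C4a, the enolate being protonated on work-up, so the O4–C4a bond and ring B arise in one desilylation/intramolecular oxa-Michael cascade. The closest known reaction type is the desymmetrising intramolecular oxa-Michael addition of 4-(2-hydroxyethoxy)cyclohexa-2,5-dienones, which gives cis-fused 1,4-dioxane-annulated cyclohexenones. The closure is 6-exo-trig (O4, C3, C2, O1, C8a, C4a in the ring, C5 outside it). The new centres C4a and C8a are controlled by the tether, because O4 must arrive on the dienone face that carries O1 (hence cis fusion), and by the C2 methyl and C3 aryl groups, which should steer attack to the diastereotopic alkene that puts the carbocycle on the face of ring B opposite to them; both centres are erased in step 8. The selectivity that matters is constitutional (O4 ortho to the O1-bearing carbon and meta to the future allyl carbon), and it is secured because O1 is locked on the ketal carbon under non-acidic conditions, the carbonyl marks the allyl position, and the two β-carbons are equivalent. C2 and C3 undergo no bond change, so the cis (2S,3R) pair is preserved, which a closure at the benzylic carbon could not guarantee.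

**Step 8**
Reactants: 12 the bicyclic enone of step 7; 13 allylmagnesium bromide
Product: 15 (2S,3R)-2-methyl-6-(prop-2-en-1-yl)-3-(3,4,5-trimethoxyphenyl)-2,3-dihydro-1,4-benzodioxine (target), via tertiary allylic alcohol 14 (not isolated)
Conditions: 13, LaCl3·2LiCl (0.3 equiv), THF, −78 °C; then HCl (4 M in 1,4-dioxane), −78 → 0 °C
Reagents that add atoms: none
Why: Grignard 1,2-addition to the enone carbonyl (fast six-centre allyl delivery, the lanthanum salt curbing enolisation, allyl expected anti to the two ring-B oxygens at a C6 centre that is erased at once) is followed by acid-induced eliminative aromatisation, in which the exocyclic C8a–OMe bond and the tertiary allylic C6–OH ionise and the C4a and C5 protons are lost, endocyclic C8a–O1 cleavage being reversed by fast re-closure as in glycoside chemistry and the conditions being too mild to ionise the benzylic C3–O4 bond.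

**Compound list**
1 | methyl (R)-lactate | C[C@@H](O)C(=O)OC | starting material
2 | 4-(benzyloxy)phenol | Oc1ccc(OCc2ccccc2)cc1 | starting material
3 | methyl (S)-2-[4-(benzyloxy)phenoxy]propanoate | C[C@H](Oc1ccc(OCc2ccccc2)cc1)C(=O)OC | intermediate
4 | 3,4,5-trimethoxyphenylmagnesium bromide | COc1cc([Mg]Br)cc(OC)c1OC | starting material
5 | (S)-2-[4-(benzyloxy)phenoxy]-N-methoxy-N-methylpropanamide (Weinreb amide) | C[C@H](Oc1ccc(OCc2ccccc2)cc1)C(=O)N(C)OC | intermediate
6 | (S)-2-[4-(benzyloxy)phenoxy]-1-(3,4,5-trimethoxyphenyl)propan-1-one | C[C@H](Oc1ccc(OCc2ccccc2)cc1)C(=O)c1cc(OC)c(OC)c(OC)c1 | intermediate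
7 | (1R,2S)-2-[4-(benzyloxy)phenoxy]-1-(3,4,5-trimethoxyphenyl)propan-1-ol | C[C@H](Oc1ccc(OCc2ccccc2)cc1)[C@H](O)c1cc(OC)c(OC)c(OC)c1 | intermediate
8 | tert-butyl{[(1R,2S)-2-[4-(benzyloxy)phenoxy]-1-(3,4,5-trimethoxyphenyl)propyl]oxy}dimethylsilane | C[C@H](Oc1ccc(OCc2ccccc2)cc1)[C@H](O[Si](C)(C)C(C)(C)C)c1cc(OC)c(OC)c(OC)c1 | intermediate
9 | 4-{[(1R,2S)-1-[(tert-butyldimethylsilyl)oxy]-1-(3,4,5-trimethoxyphenyl)propan-2-yl]oxy}phenol | C[C@H](Oc1ccc(O)cc1)[C@H](O[Si](C)(C)C(C)(C)C)c1cc(OC)c(OC)c(OC)c1 | intermediate
10 | 4-{[(1R,2S)-1-[(tert-butyldimethylsilyl)oxy]-1-(3,4,5-trimethoxyphenyl)propan-2-yl]oxy}-4-methoxycyclohexa-2,5-dien-1-one | C[C@H](OC1(OC)C=CC(=O)C=C1)[C@H](O[Si](C)(C)C(C)(C)C)c1cc(OC)c(OC)c(OC)c1 | intermediate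
11 | 4-{[(1R,2S)-1-hydroxy-1-(3,4,5-trimethoxyphenyl)propan-2-yl]oxy}-4-methoxycyclohexa-2,5-dien-1-one (formed as its tetrabutylammonium alkoxide) | C[C@H](OC1(OC)C=CC(=O)C=C1)[C@H](O)c1cc(OC)c(OC)c(OC)c1 | intermediate
12 | (2S,3R,4aR,8aS)-8a-methoxy-2-methyl-3-(3,4,5-trimethoxyphenyl)-2,3,4a,8a-tetrahydro-1,4-benzodioxin-6(5H)-one (cis-fused, expected major diastereomer) | C[C@@H]1O[C@@]2(OC)C=CC(=O)C[C@H]2O[C@@H]1c1cc(OC)c(OC)c(OC)c1 | intermediate
13 | allylmagnesium bromide | C=CC[Mg]Br | starting material
14 | (2S,3R,4aR,6S,8aS)-8a-methoxy-2-methyl-6-(prop-2-en-1-yl)-3-(3,4,5-trimethoxyphenyl)-2,3,4a,5,6,8a-hexahydro-1,4-benzodioxin-6-ol (expected major epimer) | C[C@@H]1O[C@@]2(OC)C=C[C@](O)(CC=C)C[C@H]2O[C@@H]1c1cc(OC)c(OC)c(OC)c1 | intermediate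
15 | (2S,3R)-2-methyl-6-(prop-2-en-1-yl)-3-(3,4,5-trimethoxyphenyl)-2,3-dihydro-1,4-benzodioxine | C=CCc1ccc2c(c1)O[C@H](c1cc(OC)c(OC)c(OC)c1)[C@H](C)O2 | target

**Count**
Total steps: 8. Longest linear sequence: 8 steps (1 → 15).

**Steps most likely to fail**

Step 7. The conjugate addition is reversible, and the strain of the cis methyl/aryl pair in ring B may hold the equilibrium on the open side. The basic fluoride may also degrade the quinone monoketal before closure.
The fallback closes the same O4–C4a bond on an intact arene by palladium-catalysed intramolecular aryl etherification (Buchwald–Hartwig type).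
- It sets out from 1, which undergoes Mitsunobu reaction with purchased 2-bromo-4-chlorophenol F1 to give methyl (S)-2-(2-bromo-4-chlorophenoxy)propanoate F2.
- The procedures of steps 2 and 3 (with 4) then lead through the Weinreb amide F3 and the aryl ketone F4 to the (1R,2S)-alcohol F5.
- Pd(OAc)2, 2-(di-tert-butylphosphino)-1,1'-binaphthyl, Cs2CO3, toluene, 65 °C should couple the alkoxide at the bromide only and give the 6-chlorobenzodioxine F6.
- Suzuki–Miyaura allylation of the chloride (allylboronic acid pinacol ester, Pd(OAc)2, SPhos, K3PO4, THF–H2O) comes back to the route at 15.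

Step 8. The Grignard reagent may enolise the β-alkoxy ketone, which would reopen ring B by retro-oxa-Michael elimination before carbonyl addition can occur.
The fallback aromatises first and brings in the allyl group by cross-coupling.
- It sets out from 12, which catalytic camphorsulfonic acid in CH2Cl2 should convert, by loss of methanol and tautomerisation, into (2S,3R)-2-methyl-3-(3,4,5-trimethoxyphenyl)-2,3-dihydro-1,4-benzodioxin-6-ol F7.
- Tf2O and pyridine give the aryl triflate F8.
- Stille coupling (allyltributylstannane, Pd(PPh3)4, LiCl, DMF) comes back to the route at 15.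

Step 3. Chelation by the weakly basic aryloxy oxygen may be incomplete, giving poor facial selectivity, and enolisation of the ketone may erode C2.
The fallback sets C3 in the C–C bond-forming event instead of by hydride delivery.
- It sets out from 3, which DIBAL-H (CH2Cl2, −78 °C) reduces to (S)-2-[4-(benzyloxy)phenoxy]propanal F9.
- Addition of 4 in THF at −78 °C under polar Felkin–Anh control (aryl anti to the aryloxy group) should give the anti adduct and comes back to the route at 7.

**Further compounds**
F1 | step 7 | 2-bromo-4-chlorophenol (purchased) | Oc1ccc(Cl)cc1Br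
F2 | step 7 | methyl (S)-2-(2-bromo-4-chlorophenoxy)propanoate | C[C@H](Oc1ccc(Cl)cc1Br)C(=O)OC
F3 | step 7 | (S)-2-(2-bromo-4-chlorophenoxy)-N-methoxy-N-methylpropanamide | C[C@H](Oc1ccc(Cl)cc1Br)C(=O)N(C)OC
F4 | step 7 | (S)-2-(2-bromo-4-chlorophenoxy)-1-(3,4,5-trimethoxyphenyl)propan-1-one | C[C@H](Oc1ccc(Cl)cc1Br)C(=O)c1cc(OC)c(OC)c(OC)c1
F5 | step 7 | (1R,2S)-2-(2-bromo-4-chlorophenoxy)-1-(3,4,5-trimethoxyphenyl)propan-1-ol | C[C@H](Oc1ccc(Cl)cc1Br)[C@H](O)c1cc(OC)c(OC)c(OC)c1
F6 | step 7 | (2S,3R)-6-chloro-2-methyl-3-(3,4,5-trimethoxyphenyl)-2,3-dihydro-1,4-benzodioxine | C[C@@H]1Oc2ccc(Cl)cc2O[C@@H]1c1cc(OC)c(OC)c(OC)c1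
F7 | step 8 | (2S,3R)-2-methyl-3-(3,4,5-trimethoxyphenyl)-2,3-dihydro-1,4-benzodioxin-6-ol | C[C@@H]1Oc2ccc(O)cc2O[C@@H]1c1cc(OC)c(OC)c(OC)c1
F8 | step 8 | (2S,3R)-2-methyl-3-(3,4,5-trimethoxyphenyl)-2,3-dihydro-1,4-benzodioxin-6-yl trifluoromethanesulfonate | C[C@@H]1Oc2ccc(OS(=O)(=O)C(F)(F)F)cc2O[C@@H]1c1cc(OC)c(OC)c(OC)c1
F9 | step 3 | (S)-2-[4-(benzyloxy)phenoxy]propanal | C[C@H](Oc1ccc(OCc2ccccc2)cc1)C=O
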